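(The runs stem from a simulated flask with made-up constants, noise included.)

The ratio of Jc to Ja charged in south is 0.950, and we think that ratio is the thing to watch in this flask at 85 °C.

| flask | Ja | Jc | Jb | temperature | remark | time |
|---|---|---|---|---|---|---|
| Sunday's | 31 mM | 0.95 equiv | 0.09 mol% | 48 °C | run made earlier |  |
| Thursday's | 31 mM | 0.95 equiv | 0.36 mol% | 75 °C | run made earlier |  |
| Wednesday's | 16 mM | 0.95 equiv | 0.18 mol% | 48 °C | run made earlier |  |
| south-east | 31 mM | 0.950 equiv | 0.18 mol% | 35 °C |  | 6.0 h |
| north | 31 mM | 0.950 equiv | 0.18 mol% | 60 °C |  | 6.0 h |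
| south | 31 mM | 0.950 equiv | 0.18 mol% | 85 °C |  | 6.0 h |

- Sunday's (time / h: Jf / %, Ja / %, Jd / %): 0.250: 0, 98, 1; 0.833: 3, 93, 6; 1.50: 0, 88, 9; 2.00: 3, 86, 11; 3.00: 5, 78, 17
- Thursday's (time / min: Jf / %, Ja / %, Jd / %): 4.00: 0, 94, 4; 12.0: 3, 81, 13; 25.0: 9, 65, 24; 30.0: 13, 60, 31; 50.0: 22, 44, 33
- Wednesday's (time / h: Jf / %, Ja / %, Jd / %): 0.667: 1, 95, 4; 1.33: 2, 89, 8; 2.00: 0, 84, 14; 2.50: 1, 81, 16; 3.00: 3, 78, 19

(scatter of a reading: 1.5 percentage points)

* which of these there is most of at the end, counted by the Ja in it, south-east (Jd / Jf / Ja)
* which of these there is most of at the end, counted by the Ja in it, north (Jd / Jf / Ja)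
* which of these there is most of at the end, counted by the Ja in it, south (Jd / Jf / Ja)
* final amount of the leader among these, as a percentage of the Ja charged, in south-east
* final amount of the leader among these, as a percentage of the Ja charged, in north
* final amount of the leader among these, as a percentage of the Ja charged, in south

- the analysis behind the earlier runs scatters by 1.5 percentage points, standard deviation
- a reading or a percentage of Jf counts all its forms, free or not

The bench rule treats the step from Jd to Jf as first order and counts half-lives. We apply it with Thursday's last two readings. Jf's gain per hour, divided by the mean fraction of Jd, gives a constant. Halved for south's loading, this is 0.422 h⁻¹. That makes 3.65 half-lives in 6.0 h, so the rule puts Jf in south at 87.4%.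

But a pseudo-first-order treatment needs a partner that stays in excess. Reckoning with Ja fully converted and with side products ignored, Jd plus Jf is the whole charge while Jc plus Jf is 0.950 of it. So Jc over Jd stands at or below 0.950, and the two fall together. The rule stops working there.

We therefore compute only the small thing, the shortfall of Jf below its ceiling of 0.950, which equals the Jc left as a fraction of the Ja charge. We define the pairing constant as the fraction of the charge turned into Jf per hour, divided by the fractions of Jd and Jc then present. The same readings of Thursday, with their scatter, put it at 1.09 h⁻¹, and halved for the loading at 0.544 h⁻¹. For two partners falling together, the reciprocal of the shortfall grows linearly with time, starting from the reciprocal of 0.950. That gives a shortfall of 23.2%. We let Jd stand in full from the start, and we carry the constant unchanged from Thursday's 75 °C to south's 85 °C; we expect the first to raise our Jf and the second to lower it, by amounts we have not reckoned. Our own figure for Jf in south is therefore 71.8%.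

The forecast named Ja, Jf and Jf as leaders in south-east, north and south, at 58%, 48% and 92%, holding for south that “Jf is near the 95% Jc cap”. Our figure for south differs from its 92%.

South-east ended with Ja in the lead at 61.5%, north with Jf at 50.5% and south with Jf at 75.0%.

    Ja + Jb → Jb + Jd (k = 0.440 L mol⁻¹ s⁻¹, Ea = 40.0 kJ mol⁻¹)
    Jb + Jd ⇌ Jg (K = 22.0 L mol⁻¹, k = 9.20 L mol⁻¹ s⁻¹, Ea = 50.0 kJ mol⁻¹, ΔH = −20.0 kJ mol⁻¹)
    Jc + Jg → Jb + Jf (k = 2.50 L mol⁻¹ s⁻¹, Ea = 39.0 kJ mol⁻¹)
    2 Ja → Je (k = 1.20 × 10⁻⁶ L mol⁻¹ s⁻¹, Ea = 85.0 kJ mol⁻¹)
    Jb + Jf ⇌ Jh (K = 7.40 L mol⁻¹, k = 0.00420 L mol⁻¹ s⁻¹, Ea = 73.0 kJ mol⁻¹, ΔH = −46.0 kJ mol⁻¹)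
    (constants at 35 °C)

In south, the step making Jd had 90% of its turnover up to 6.00 h behind it after 3.00 h, and the step of Jc on Jg had 71%. At 6.00 h in south, with Ja at 1.23%, Jd stood at 21.9% and Jc at 20.0% of the Ja charge, against our shortfall of 23.2%; Jc's half-life by that step was then 3.5 h. For the neighbour of south with 19 mM of Ja, with equivalents, loading and time held, we take the rate as going with the amounts of Jc, Jd and catalyst together and scale the constant by the square of the charge ratio to 0.204 h⁻¹. That gives Jf in this neighbour at 51.1%. The computed neighbour holds 51.7%.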